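**Assumption:** CAL-B acetylates the same enantiotopic CH2OH arm of chromene diol 9 as it does in the analogous chroman-2,2-dimethanols, giving the (S)-monoacetate 10 as drawn. This sense is assigned by analogy from memory of that precedent, not verified for this substrate.

## Retrosynthetic overview
1. Target ⇐ silyl and ester deprotection of a (Z)-enoate made by Still–Gennari olefination of C7′ aldehyde 24 with α-homoprenyl phosphonate 27.
2. Aldehyde 24 ⇐ C1′–C2′ bond by alkylating a geranyl-derived (E)-allylic sulfone 20 with chromenylmethyl triflate 16, then Pd/hydride desulfonylation.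
3. (S)-Chromenylmethanol 15 ⇐ prochiral 2,2-bis(hydroxymethyl)-2H-chromene 9 by lipase-catalysed desymmetrising acetylation, which sets the only stereocentre; the acetylated arm is then reduced to CH3.
4. Diol 9 ⇐ spiro-chromanone 5 (Kabbe annulation of a 2-hydroxyacetophenone with 2,2-dimethyl-1,3-dioxan-5-one), converted to the 2H-chromene via enol triflate reduction.
5. Ring order: the arene is bought; the pyran ring is the only ring built (step 3) and is dehydrogenated to the chromene in steps 5–6.

## Route

**Step 1**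
Reactants: 1, 4-methoxy-2-methylphenol
Product: 2, 1-(2-hydroxy-5-methoxy-3-methylphenyl)ethanone
Conditions: Ac2O, BF3·OEt2, 90 °C; aq. NaOAc work-up
Reagents that add atoms: acetic anhydride, CC(=O)OC(C)=O
Why: One-pot O-acetylation/Fries rearrangement; the acyl group goes to the only free position ortho to the phenol OH through the BF2 chelate.

**Step 2**
Reactants: 2
Product: 3, 1-(2,5-dihydroxy-3-methylphenyl)ethanone
Conditions: BBr3, CH2Cl2, −78 → 0 °C
Reagents that add atoms: none
Why: Lewis-acid aryl methyl ether cleavage, done early so the phenol can later carry a fluoride-labile group; the ketone is untouched.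

**Step 3**
Reactants: 3; 4, 2,2-dimethyl-1,3-dioxan-5-one
Product: 5, 6-hydroxy-2′,2′,8-trimethylspiro[chromane-2,5′-[1,3]dioxan]-4-one
Conditions: pyrrolidine, toluene, 4 Å MS, rt → 80 °C, Ar
Reagents that add atoms: none
Why: Kabbe condensation (enamine/iminium aldol condensation, then 6-endo oxa-Michael closure) forms the pyranone ring; C2 bears two identical CH2O arms, so no stereocentre is created.

**Step 4**
Reactants: 5
Product: 6, 2′,2′,8-trimethyl-6-(triisopropylsilyloxy)spiro[chromane-2,5′-[1,3]dioxan]-4-one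
Conditions: TIPSCl, imidazole, DMF, rt
Reagents that add atoms: triisopropylsilyl chloride, CC(C)[Si](Cl)(C(C)C)C(C)C
Why: Silylation of the only free OH; an aryl TIPS ether tolerates the bases, hydrides, organolithium and mild acids used later and comes off with fluoride at the end.

**Step 5**
Reactants: 6
Product: 7, 2′,2′,8-trimethyl-6-(triisopropylsilyloxy)spiro[chromene-2,5′-[1,3]dioxan]-4-yl trifluoromethanesulfonate
Conditions: KHMDS, THF, −78 °C; then PhNTf2, −78 → 0 °C
Reagents that add atoms: N-phenyl-bis(trifluoromethanesulfonimide), O=S(=O)(N(c1ccccc1)S(=O)(=O)C(F)(F)F)C(F)(F)F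
Why: Kinetic enolisation at C3 and O-triflation give the enol triflate; this installs C3=C4 without passing through a racemic C4 alcohol.

**Step 6**
Reactants: 7
Product: 8, 2′,2′,8-trimethyl-6-(triisopropylsilyloxy)spiro[chromene-2,5′-[1,3]dioxane]
Conditions: Pd(OAc)2 (5 mol %), PPh3, HCO2H, n-Bu3N, DMF, 60 °C
Reagents that add atoms: none
Why: Pd-catalysed formate reduction of a vinyl triflate (Cacchi reduction) gives the 2H-chromene; acetonide and aryl silyl ether are inert.

**Step 7**
Reactants: 8
Product: 9, [8-methyl-6-(triisopropylsilyloxy)-2H-chromene-2,2-diyl]dimethanol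
Conditions: AcOH/THF/H2O (3:1:1), 45 °C
Reagents that add atoms: none
Why: Mild acetal hydrolysis frees the prochiral 1,3-diol; the aryl TIPS ether and chromene survive dilute acid.

**Step 8**
Reactants: 9
Product: 10, [(2S)-2-(hydroxymethyl)-8-methyl-6-(triisopropylsilyloxy)-2H-chromen-2-yl]methyl acetate
Conditions: immobilised Candida antarctica lipase B (a lipase), vinyl acetate, t-BuOMe, 25 °C; filter, use promptly
Reagents that add atoms: vinyl acetate, C=COC(C)=O
Why: The lipase transfers acetyl irreversibly to one of the two enantiotopic CH2OH groups (catalytic enantioselective desymmetrisation), creating the C2 quaternary stereocentre, the first and only one in the route.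

**Step 9**
Reactants: 10
Product: 11, [(2R)-2-{[tert-butyl(dimethyl)silyl]oxymethyl}-8-methyl-6-(triisopropylsilyloxy)-2H-chromen-2-yl]methyl acetate
Conditions: TBSCl, imidazole, CH2Cl2, 0 °C
Reagents that add atoms: tert-butyldimethylsilyl chloride, CC(C)(C)[Si](C)(C)Cl
Why: Silylation under mild conditions caps the free arm before any 1,3-acyl migration (which would racemise C2) can occur; the descriptor changes only through CIP priorities.

**Step 10**
Reactants: 11
Product: 12, [(2R)-2-{[tert-butyl(dimethyl)silyl]oxymethyl}-8-methyl-6-(triisopropylsilyloxy)-2H-chromen-2-yl]methanol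
Conditions: DIBAL-H, CH2Cl2, −78 °C; Rochelle salt
Reagents that add atoms: none
Why: Reductive acetate removal at low temperature avoids alkoxide conditions that could cause silyl migration or cleave the aryl silyl ether.

**Step 11**
Reactants: 12
Product: 13, [(2S)-2-{[tert-butyl(dimethyl)silyl]oxymethyl}-8-methyl-6-(triisopropylsilyloxy)-2H-chromen-2-yl]methyl trifluoromethanesulfonate
Conditions: Tf2O, pyridine, CH2Cl2, −78 → −20 °C; used crude
Reagents that add atoms: triflic anhydride, O=S(=O)(OS(=O)(=O)C(F)(F)F)C(F)(F)F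
Why: Sulfonylation activates the neopentyl-type primary alcohol; the β-aryloxy group disfavours ionisation, so the triflate is stable cold.

**Step 12**
Reactants: 13
Product: 14, tert-butyl{[(2S)-2,8-dimethyl-6-(triisopropylsilyloxy)-2H-chromen-2-yl]methoxy}dimethylsilane
Conditions: LiEt3BH, THF, −78 → 0 °C
Reagents that add atoms: none
Why: SN2 hydride displacement of the triflate turns the former acetate arm into the C2 methyl; the other arm is a silyl ether, so neither oxetane formation nor arm scrambling is possible.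

**Step 13**
Reactants: 14
Product: 15, [(2S)-2,8-dimethyl-6-(triisopropylsilyloxy)-2H-chromen-2-yl]methanol
Conditions: CSA (cat.), MeOH/CH2Cl2, 0 °C → rt
Reagents that add atoms: none
Why: Acid-catalysed solvolysis removes the alkyl TBS ether selectively, since aryl silyl ethers are much more acid-stable.

**Step 14**
Reactants: 15
Product: 16, [(2S)-2,8-dimethyl-6-(triisopropylsilyloxy)-2H-chromen-2-yl]methyl trifluoromethanesulfonate
Conditions: Tf2O, pyridine, CH2Cl2, −78 → −20 °C; used crude
Reagents that add atoms: triflic anhydride, O=S(=O)(OS(=O)(=O)C(F)(F)F)C(F)(F)F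
Why: A triflate is needed for SN2 at this hindered primary carbon in the fragment coupling.

**Step 15**
Reactants: 17, geranyl bromide [(E)-1-bromo-3,7-dimethylocta-2,6-diene]
Product: 18, (E)-geranyl phenyl sulfone
Conditions: PhSO2Na, DMF, rt
Reagents that add atoms: sodium benzenesulfinate, [Na+].[O-]S(=O)c1ccccc1
Why: S-alkylation of sulfinate (SN2) gives the allylic sulfone with the (E)-trisubstituted olefin of geraniol intact.

**Step 16**
Reactants: 18
Product: 19, (E)-4-methyl-6-(phenylsulfonyl)hex-4-en-1-ol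
Conditions: O3 (1 equiv, Sudan III end-point), CH2Cl2/MeOH, pyridine, −78 °C; then NaBH4, −78 → 0 °C
Reagents that add atoms: ozone, [O-][O+]=O
Why: Chemoselective ozonolysis of the electron-rich terminal olefin (the allylic-sulfone olefin is deactivated) with reductive work-up gives the C6 alcohol directly.

**Step 17**
Reactants: 19
Product: 20, tert-butyldimethyl{[(E)-4-methyl-6-(phenylsulfonyl)hex-4-en-1-yl]oxy}silane
Conditions: TBSCl, imidazole, DMF, rt
Reagents that add atoms: tert-butyldimethylsilyl chloride, CC(C)(C)[Si](C)(C)Cl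
Why: Standard silylation masks the alcohol before sulfone metalation.

**Step 18**
Reactants: 16; 20
Product: 21, (2R)-2-[(E)-7-{[tert-butyl(dimethyl)silyl]oxy}-4-methyl-2-(phenylsulfonyl)hept-3-en-1-yl]-2,8-dimethyl-6-(triisopropylsilyloxy)-2H-chromene (epimer mixture at C–SO2Ph)
Conditions: 20, n-BuLi, THF/HMPA, −78 °C; then 16, −78 → −40 °C
Reagents that add atoms: none
Why: α-Alkylation of the lithiated allylic sulfone by the primary triflate (Julia-type sulfone alkylation) forms C1′–C2′ without touching C2; the sulfone-bearing stereocentre is removed in the next step.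

**Step 19**
Reactants: 21
Product: 22, (2R)-2-[(E)-7-{[tert-butyl(dimethyl)silyl]oxy}-4-methylhept-3-en-1-yl]-2,8-dimethyl-6-(triisopropylsilyloxy)-2H-chromene
Conditions: PdCl2(dppp) (10 mol %), LiEt3BH, THF, 0 °C
Reagents that add atoms: none
Why: Pd-catalysed reductive desulfonylation via a π-allyl with hydride delivery to the less substituted terminus keeps the olefin position and E geometry; a dissolving metal is avoided because it would reduce the styrenyl C3=C4.

**Step 20**
Reactants: 22
Product: 23, (E)-7-[(2R)-2,8-dimethyl-6-(triisopropylsilyloxy)-2H-chromen-2-yl]-4-methylhept-4-en-1-ol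
Conditions: CSA (cat.), MeOH/CH2Cl2, 0 °C
Reagents that add atoms: none
Why: Selective acidic cleavage of the primary alkyl TBS ether in the presence of the aryl TIPS ether; conditions are too mild to ionise the chromene C2–O bond.

**Step 21**
Reactants: 23
Product: 24, (E)-7-[(2R)-2,8-dimethyl-6-(triisopropylsilyloxy)-2H-chromen-2-yl]-4-methylhept-4-enal
Conditions: Dess–Martin periodinane, NaHCO3, CH2Cl2, 0 °C → rt
Reagents that add atoms: none
Why: Neutral Dess–Martin oxidation gives the aldehyde without olefin migration.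

**Step 22**
Reactants: 25, methyl 2-[bis(2,2,2-trifluoroethoxy)phosphoryl]acetate; 26, 5-bromo-2-methylpent-2-ene
Product: 27, methyl 2-[bis(2,2,2-trifluoroethoxy)phosphoryl]-6-methylhept-5-enoate (racemic at C2)
Conditions: NaH, DMF, 0 °C; then 26, n-Bu4NI (cat.), 50 °C
Reagents that add atoms: none
Why: C-alkylation of the stabilised phosphonoacetate anion installs the homoprenyl branch; the racemic α-centre disappears in the olefination.

**Step 23**
Reactants: 24; 27
Product: 28, methyl (2Z,6E)-9-[(2R)-2,8-dimethyl-6-(triisopropylsilyloxy)-2H-chromen-2-yl]-6-methyl-2-(4-methylpent-3-en-1-yl)nona-2,6-dienoate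
Conditions: 27, KHMDS, 18-crown-6, THF, −78 °C; then 24, −78 °C
Reagents that add atoms: none
Why: Still–Gennari olefination; fast irreversible elimination from the kinetically formed adduct of the trifluoroethyl phosphonate places the ester cis to the chain, giving the (Z)-trisubstituted enoate.

**Step 24**
Reactants: 28
Product: 29, (R)-sargachromenol methyl ester
Conditions: TBAF, THF, 0 °C; aq. NH4Cl
Reagents that add atoms: none
Why: Fluoride cleaves the aryl Si–O bond rapidly under non-acidic conditions that leave the chromene, olefins and ester alone.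

**Step 25**
Reactants: 29
Product: 30, (R)-sargachromenol
Conditions: LiOH·H2O, degassed THF/MeOH/H2O, 40 °C, Ar; then aq. citric acid to pH 4, 0 °C
Reagents that add atoms: lithium hydroxide/water, [Li+].[OH-] and O
Why: BAc2 saponification of the methyl ester under mild, oxygen-free conditions gives the acid without Z→E isomerisation or phenol oxidation; C2 is not involved.

## Compound list
1 | 4-methoxy-2-methylphenol | COc1ccc(O)c(C)c1 | starting material
2 | 1-(2-hydroxy-5-methoxy-3-methylphenyl)ethanone | CC(=O)c1cc(OC)cc(C)c1O | intermediate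
3 | 1-(2,5-dihydroxy-3-methylphenyl)ethanone | CC(=O)c1cc(O)cc(C)c1O | intermediate
4 | 2,2-dimethyl-1,3-dioxan-5-one | CC1(C)OCC(=O)CO1 | starting material
5 | 6-hydroxy-2′,2′,8-trimethylspiro[chromane-2,5′-[1,3]dioxan]-4-one | O=C1CC2(COC(C)(C)OC2)Oc2c(C)cc(O)cc21 | intermediate
6 | 6-TIPS ether of 5 | O=C1CC2(COC(C)(C)OC2)Oc2c(C)cc(O[Si](C(C)C)(C(C)C)C(C)C)cc21 | intermediate
7 | spiro-chromen-4-yl triflate | O=S(=O)(OC1=CC2(COC(C)(C)OC2)Oc2c(C)cc(O[Si](C(C)C)(C(C)C)C(C)C)cc21)C(F)(F)F | intermediate
8 | spiro-2H-chromene acetonide | CC1(C)OCC2(CO1)C=Cc1cc(O[Si](C(C)C)(C(C)C)C(C)C)cc(C)c1O2 | intermediate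
9 | [8-methyl-6-(triisopropylsilyloxy)-2H-chromene-2,2-diyl]dimethanol | OCC1(CO)C=Cc2cc(O[Si](C(C)C)(C(C)C)C(C)C)cc(C)c2O1 | intermediate
10 | (S)-monoacetate | OC[C@]1(COC(C)=O)C=Cc2cc(O[Si](C(C)C)(C(C)C)C(C)C)cc(C)c2O1 | intermediate
11 | (R)-TBS ether acetate | CC(C)(C)[Si](C)(C)OC[C@]1(COC(C)=O)C=Cc2cc(O[Si](C(C)C)(C(C)C)C(C)C)cc(C)c2O1 | intermediate
12 | (R)-mono-TBS diol | CC(C)(C)[Si](C)(C)OC[C@]1(CO)C=Cc2cc(O[Si](C(C)C)(C(C)C)C(C)C)cc(C)c2O1 | intermediate
13 | (S)-TBS ether triflate | CC(C)(C)[Si](C)(C)OC[C@]1(COS(=O)(=O)C(F)(F)F)C=Cc2cc(O[Si](C(C)C)(C(C)C)C(C)C)cc(C)c2O1 | intermediate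
14 | (S)-2-methyl TBS ether | CC(C)(C)[Si](C)(C)OC[C@]1(C)C=Cc2cc(O[Si](C(C)C)(C(C)C)C(C)C)cc(C)c2O1 | intermediate
15 | [(2S)-2,8-dimethyl-6-(triisopropylsilyloxy)-2H-chromen-2-yl]methanol | OC[C@]1(C)C=Cc2cc(O[Si](C(C)C)(C(C)C)C(C)C)cc(C)c2O1 | intermediate
16 | (S)-chromenylmethyl triflate | O=S(=O)(OC[C@]1(C)C=Cc2cc(O[Si](C(C)C)(C(C)C)C(C)C)cc(C)c2O1)C(F)(F)F | intermediate
17 | geranyl bromide | CC(C)=CCC/C(C)=C/CBr | starting material
18 | (E)-geranyl phenyl sulfone | CC(C)=CCC/C(C)=C/CS(=O)(=O)c1ccccc1 | intermediate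
19 | (E)-4-methyl-6-(phenylsulfonyl)hex-4-en-1-ol | OCCC/C(C)=C/CS(=O)(=O)c1ccccc1 | intermediate
20 | TBS ether of 19 | CC(C)(C)[Si](C)(C)OCCC/C(C)=C/CS(=O)(=O)c1ccccc1 | intermediate
21 | coupled sulfone (2R; sulfone carbon unassigned) | CC(C)(C)[Si](C)(C)OCCC/C(C)=C/C(C[C@]1(C)C=Cc2cc(O[Si](C(C)C)(C(C)C)C(C)C)cc(C)c2O1)S(=O)(=O)c1ccccc1 | intermediate
22 | desulfonylated bis-silyl ether (2R) | CC(C)(C)[Si](C)(C)OCCC/C(C)=C/CC[C@]1(C)C=Cc2cc(O[Si](C(C)C)(C(C)C)C(C)C)cc(C)c2O1 | intermediate
23 | (E)-7-[(2R)-chromen-2-yl]-4-methylhept-4-en-1-ol | OCCC/C(C)=C/CC[C@]1(C)C=Cc2cc(O[Si](C(C)C)(C(C)C)C(C)C)cc(C)c2O1 | intermediate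
24 | (E)-7-[(2R)-chromen-2-yl]-4-methylhept-4-enal | O=CCC/C(C)=C/CC[C@]1(C)C=Cc2cc(O[Si](C(C)C)(C(C)C)C(C)C)cc(C)c2O1 | intermediate
25 | methyl 2-[bis(2,2,2-trifluoroethoxy)phosphoryl]acetate | COC(=O)CP(=O)(OCC(F)(F)F)OCC(F)(F)F | starting material
26 | 5-bromo-2-methylpent-2-ene | CC(C)=CCCBr | starting material
27 | methyl 2-[bis(2,2,2-trifluoroethoxy)phosphoryl]-6-methylhept-5-enoate (racemic) | COC(=O)C(CCC=C(C)C)P(=O)(OCC(F)(F)F)OCC(F)(F)F | intermediate
28 | TIPS-protected (2Z,6E)-methyl ester (2R) | CC(C)=CCC/C(=C/CC/C(C)=C/CC[C@]1(C)C=Cc2cc(O[Si](C(C)C)(C(C)C)C(C)C)cc(C)c2O1)C(=O)OC | intermediate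
29 | (R)-sargachromenol methyl ester | CC(C)=CCC/C(=C/CC/C(C)=C/CC[C@]1(C)C=Cc2cc(O)cc(C)c2O1)C(=O)OC | intermediate
30 | (R)-sargachromenol | CC(C)=CCC/C(=C/CC/C(C)=C/CC[C@]1(C)C=Cc2cc(O)cc(C)c2O1)C(=O)O | target

## Summary
- Total step count: 25.
- Longest linear sequence: 21 steps (1 → 30 through steps 1–14, 18–21, 23–25).

Three steps most likely to fail, each with a fallback:
1. **Step 8 (lipase desymmetrisation of a new chromene substrate; sense and ee are by analogy).** Fallback: run the enzyme in the hydrolytic direction on the diacetate of 9, which gives the antipodal monoacetate, and swap the fates of the two arms (free arm → tosylate → hydride → CH3; ester arm → side chain).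
2. **Step 18 (SN2 of a sulfone anion at a neopentyl-type triflate).** Fallback: oxidise 15 to the aldehyde, Wittig-methylenate to the 2-vinylchromene, hydroborate the terminal vinyl with 9-BBN, and B-alkyl Suzuki–Miyaura couple with (E)-5-iodo-4-methylpent-4-en-1-ol TBS ether (from pent-4-yn-1-ol by Zr-catalysed carboalumination/iodination) to reach 22 directly.
3. **Step 3 (Kabbe annulation with a self-condensing α,α′-dialkoxy ketone).** Fallback: convert 4 by HWE homologation, reduction and oxidation to (2,2-dimethyl-1,3-dioxan-5-ylidene)acetaldehyde and condense it with 2-methyl-4-(triisopropylsilyloxy)phenol (PhB(OH)2/AcOH, ortho-quinone-methide formation then oxa-6π electrocyclisation) to give spiro-chromene 8 directly.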